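**Retrosynthetic overview**

1. Target 14 is 3-henicosyl-5-methoxy-2-methyl-1,4-benzoquinone (achiral); the ring is numbered C1(=O), C2–CH3, C3–C21H43, C4(=O), C5–OCH3, C6–H.
2. Final disconnection: the ring is cut at C1–C6, C5–C4 and C4–C3 into alkenyl(methoxy)carbene chromium complex 9 (C1, C2, C3 with the methyl group and the chain), methoxyethyne 12 (C6, C5 with the methoxy group) and one CO ligand (C4). This is a three-component [3+2+1] Dötz benzannulation, with oxidation to the quinone in the same flask.
3. Enabling feature: in the single six-membered ring the carbonyl carbons C1 and C4 are para, and between them lie the unsubstituted C6–H (next to C1) and the methoxy-bearing C5 (next to C4). This C6–C5 edge is the imprint of a terminal alkoxyalkyne, whose size and polarisation both fix its orientation; the C2(CH3)=C3(chain) edge is the alkenyl arm of the carbene.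
4. Complex 9 is cut at its C2=C3 alkene into ethyl(methoxy)carbene complex 6 (from Cr(CO)6 and ethyllithium) and docosanal 2 (from 1-docosanol; its carbonyl carbon becomes ring C3), joined by aldol addition and dehydration.
5. Ring order: there is only one ring, and it is formed in the last step.

Key step: step 6

Remark: the chain is read as unbranched henicosyl (21 carbons); the target has no stereocenter, so the only stereochemical issue of the route is the E geometry of alkene 9.

**Route**

Step 1
Reactants: 1 1-docosanol
Product: 2 docosanal
Conditions: TEMPO (10 mol %), PhI(OAc)2 (1.1 equiv), CH2Cl2, 25–30 °C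
Reagents that add atoms: none
Why: The TEMPO/PhI(OAc)2 (oxoammonium) oxidation of a primary alcohol should stop at the aldehyde under anhydrous conditions and tolerates the waxy chain.

Step 2
Reactants: 3 chromium hexacarbonyl, 4 ethyllithium
Product: 6 pentacarbonyl(1-methoxypropylidene)chromium, via lithium acylchromate 5 (not isolated)
Conditions: Et2O, 0 °C to rt; then Me3OBF4, H2O/CH2Cl2, 0 °C
Reagents that add atoms: trimethyloxonium tetrafluoroborate, C[O+](C)C.F[B-](F)(F)F
Why: Fischer carbene synthesis: the organolithium adds to a CO ligand of Cr(CO)6 and the hard acyl oxygen of the acylchromate is methylated by the oxonium salt.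

Step 3
Reactants: 6 pentacarbonyl(1-methoxypropylidene)chromium, 2 docosanal
Product: 7 pentacarbonyl(3-hydroxy-1-methoxy-2-methyltetracosylidene)chromium (racemic, mixture of syn and anti diastereomers)
Conditions: n-BuLi (1.05 equiv), THF, −78 °C; then 2 premixed with BF3·OEt2 in CH2Cl2, −78 to −40 °C; aq NaHCO3
Reagents that add atoms: none
Why: The alpha C–H bonds of an alkyl(alkoxy)carbene complex are strongly acidic, and the stabilised anion should add to the BF3-activated aldehyde (Lewis-acid-mediated aldol addition of a Fischer carbene anion); the two new stereocenters form without control and are both erased in step 4.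

Step 4
Reactants: 7 pentacarbonyl(3-hydroxy-1-methoxy-2-methyltetracosylidene)chromium
Product: 9 pentacarbonyl[(2E)-1-methoxy-2-methyltetracos-2-en-1-ylidene]chromium, via mesylate 8 (not isolated)
Conditions: MsCl (1.5 equiv), Et3N (3 equiv), CH2Cl2, 0 °C to rt
Reagents that add atoms: none
Why: Mesylation of the secondary alcohol and E1cB elimination through the acidic alpha C–H complete the aldol condensation; the E isomer should dominate because the chain avoids the bulky C(OCH3)=Cr(CO)5 group.

Step 5
Reactants: 10 2-chloro-1,1-dimethoxyethane
Product: 12 methoxyethyne, via sodium methoxyacetylide 11 (not isolated)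
Conditions: NaNH2 (3 equiv), liquid NH3, −33 °C; then saturated aq NaCl, −70 °C; distilled into cold THF
Reagents that add atoms: none
Why: Twofold base-induced beta-elimination (loss of methanol and of HCl) of the chloroacetal, the alkyne being held as its sodium acetylide until the cold aqueous quench.

Step 6
Reactants: 9 pentacarbonyl[(2E)-1-methoxy-2-methyltetracos-2-en-1-ylidene]chromium, 12 methoxyethyne
Product: 14 3-henicosyl-5-methoxy-2-methylcyclohexa-2,5-diene-1,4-dione, via dimethoxyphenol 13 (not isolated)
Conditions: 12 (3 equiv, cold THF solution), THF, 50 °C, sealed tube, Ar; then (NH4)2Ce(NO3)6 (excess), MeCN/H2O, 0 °C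
Reagents that add atoms: water, O
Why: This is a Dötz [3+2+1] benzannulation of an alkenyl(methoxy)carbene chromium complex with an alkyne, the closest known cases being the same reaction of (E)-but-2-en-2-yl(methoxy)carbene complexes with terminal alkynes and of carbene complexes with 1-alkoxyalkynes: loss of one CO lets 12 coordinate and insert into the Cr=C bond (new bond C1–C6), the methoxy-stabilised dienylcarbene so formed inserts a CO ligand at C5 to give a chromium-bound dienylketene (new bond C5–C4), and this closes onto the alkene terminus (new bond C4–C3) before tautomerising to phenol 13. The single six-membered ring is closed by a thermal, disrotatory 6π electrocyclisation of the metal-bound dienylketene, and no stereocenter is formed. The step needs one regiochemical outcome, bonding of the alkyne CH terminus to the carbene carbon, which is secured twice: a terminal alkyne places its substituted carbon next to the CO-derived carbon for steric reasons, and the ynol ether is polarised so that its nucleophilic CH carbon attacks the electrophilic carbene carbon while the methoxy group stabilises the new carbene centre. It also needs CO insertion to win over five-membered-ring formation, which alkenyl (as opposed to aryl) chromium complexes in THF favour, and the E geometry of 9 turns the chain away from the closing termini. (NH4)2Ce(NO3)6 then strips the chromium and oxidises the 4-methoxyphenol unit of 13 to the para-quinone, the C1 methyl ether leaving as methanol with the new oxygen coming from water, while the ortho methoxy group at C5 stays.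

**Compound list**

1 | 1-docosanol | CCCCCCCCCCCCCCCCCCCCCCO | starting material
2 | docosanal | CCCCCCCCCCCCCCCCCCCCCC=O | intermediate
3 | chromium hexacarbonyl | O=C=[Cr](=C=O)(=C=O)(=C=O)(=C=O)=C=O | starting material
4 | ethyllithium | [Li]CC | starting material
5 | lithium pentacarbonyl(1-oxidopropylidene)chromate (lithium acylchromate) | CCC([O-])=[Cr](=C=O)(=C=O)(=C=O)(=C=O)=C=O.[Li+] | intermediate
6 | pentacarbonyl(1-methoxypropylidene)chromium | CCC(OC)=[Cr](=C=O)(=C=O)(=C=O)(=C=O)=C=O | intermediate
7 | pentacarbonyl(3-hydroxy-1-methoxy-2-methyltetracosylidene)chromium, racemic syn/anti mixture | CCCCCCCCCCCCCCCCCCCCCC(O)C(C)C(OC)=[Cr](=C=O)(=C=O)(=C=O)(=C=O)=C=O | intermediate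
8 | pentacarbonyl[1-methoxy-2-methyl-3-(methylsulfonyloxy)tetracosylidene]chromium (mesylate) | CCCCCCCCCCCCCCCCCCCCCC(OS(C)(=O)=O)C(C)C(OC)=[Cr](=C=O)(=C=O)(=C=O)(=C=O)=C=O | intermediate
9 | pentacarbonyl[(2E)-1-methoxy-2-methyltetracos-2-en-1-ylidene]chromium | CCCCCCCCCCCCCCCCCCCCC/C=C(\C)C(OC)=[Cr](=C=O)(=C=O)(=C=O)(=C=O)=C=O | intermediate
10 | 2-chloro-1,1-dimethoxyethane (chloroacetaldehyde dimethyl acetal) | COC(CCl)OC | starting material
11 | sodium methoxyacetylide | COC#[C-].[Na+] | intermediate
12 | methoxyethyne | COC#C | intermediate
13 | 2-henicosyl-4,6-dimethoxy-3-methylphenol | CCCCCCCCCCCCCCCCCCCCCc1c(C)c(OC)cc(OC)c1O | intermediate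
14 | 3-henicosyl-5-methoxy-2-methylcyclohexa-2,5-diene-1,4-dione | CCCCCCCCCCCCCCCCCCCCCC1=C(C)C(=O)C=C(OC)C1=O | target

**Step count and risks**

Total step count: 6. Longest linear sequence: 4 steps (steps 1, 3, 4, 6).

Steps most likely to fail:

1. Step 6. The electron-rich alkyne may insert without the following CO insertion and ring closure (alkyne oligomerisation, or arrest at the donor-stabilised dienylcarbene), or it may insert with the opposite orientation. The fallback gives up the annulation and attaches the chain to a ready-made ring by decarboxylative radical alkylation. It sets out from 2, which is oxidised (NaClO2, NaH2PO4, 2-methylbut-2-ene, t-BuOH/THF/H2O; Pinnick oxidation) to docosanoic acid F1. Commercial 2-methoxy-5-methylphenol is oxidised with (KSO3)2NO in buffered aqueous acetone (Teuber oxidation) to 2-methoxy-5-methyl-1,4-benzoquinone F2. F1 and F2 are then combined with AgNO3 (catalytic) and (NH4)2S2O8 in MeCN/H2O at 75 °C (Jacobsen–Torssell alkylation). The nucleophilic henicosyl radical should add at the ring CH next to the methyl-bearing carbon and not at the electron-rich CH next to the methoxy-bearing carbon, so the fallback comes back to the route at 14.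

2. Step 3. Addition of the hindered, weakly nucleophilic carbene anion may be incomplete or reversible, and the enolisable aldehyde may self-condense under the Lewis acid or precipitate at low temperature. The fallback makes the alkenylcarbene by the Fischer route from an alkenyllithium and replaces steps 3 and 4. It sets out from 2, which is converted (CBr4, PPh3, CH2Cl2, 0 °C; Corey–Fuchs olefination) into 1,1-dibromotricos-1-ene F3. Treatment with n-BuLi (2 equiv, THF, −78 °C) and then MeI should give tetracos-2-yne F4. Hydrozirconation with a slight excess of Cp2Zr(H)Cl in THF (equilibrating conditions, zirconium at the methyl-side carbon) followed by I2 should give (E)-2-iodotetracos-2-ene F5. Iodine–lithium exchange (t-BuLi, 2 equiv, Et2O, −78 °C) should give (Z)-tetracos-2-en-2-yllithium F6 with retention of geometry. Addition to 3 gives lithium pentacarbonyl[(2E)-2-methyl-1-oxidotetracos-2-en-1-ylidene]chromate F7, and O-methylation with Me3OBF4 comes back to the route at 9.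

3. Step 5. The alkyne boils near room temperature and polymerises easily, so much of it may be lost during distillation and transfer. The fallback uses a commercial, less volatile alkoxyalkyne and corrects the ether afterwards. It sets out from 9, which is heated with commercial ethoxyethyne (hexane solution) in THF at 50 °C to give 6-ethoxy-2-henicosyl-4-methoxy-3-methylphenol F8, not isolated. Oxidation in the same flask with (NH4)2Ce(NO3)6 should give 5-ethoxy-3-henicosyl-2-methyl-1,4-benzoquinone F9. Acid-catalysed exchange of the vinylogous ester (MeOH/CH2Cl2, catalytic H2SO4, rt) then comes back to the route at 14.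

**Further compounds**

F1 | step 6 | docosanoic acid | CCCCCCCCCCCCCCCCCCCCCC(=O)O
F2 | step 6 | 2-methoxy-5-methylcyclohexa-2,5-diene-1,4-dione | COC1=CC(=O)C(C)=CC1=O
F3 | step 3 | 1,1-dibromotricos-1-ene | CCCCCCCCCCCCCCCCCCCCCC=C(Br)Br
F4 | step 3 | tetracos-2-yne | CCCCCCCCCCCCCCCCCCCCCC#CC
F5 | step 3 | (E)-2-iodotetracos-2-ene | CCCCCCCCCCCCCCCCCCCCC/C=C(\C)I
F6 | step 3 | (Z)-tetracos-2-en-2-yllithium | CCCCCCCCCCCCCCCCCCCCC/C=C(\C)[Li]
F7 | step 3 | lithium pentacarbonyl[(2E)-2-methyl-1-oxidotetracos-2-en-1-ylidene]chromate | CCCCCCCCCCCCCCCCCCCCC/C=C(\C)C([O-])=[Cr](=C=O)(=C=O)(=C=O)(=C=O)=C=O.[Li+]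
F8 | step 5 | 6-ethoxy-2-henicosyl-4-methoxy-3-methylphenol | CCCCCCCCCCCCCCCCCCCCCc1c(C)c(OC)cc(OCC)c1O
F9 | step 5 | 5-ethoxy-3-henicosyl-2-methylcyclohexa-2,5-diene-1,4-dione | CCCCCCCCCCCCCCCCCCCCCC1=C(C)C(=O)C=C(OCC)C1=O
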